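I reckon the fall of target, not its rise, because Thursday's is read at 30 h, long after the highest reading of the south-east run at 8.00 h.

| setting | south-east | east | north-west | south-west | Friday's | Sunday's | Thursday's | Saturday's |
|---|---|---|---|---|---|---|---|---|
| substrate | 0.30 M | 0.30 M | 0.30 M | 0.30 M | 0.30 M (fed, over 20 h) | 0.30 M | 0.30 M | 0.30 M (fed, over 20 h) |
| first nucleophile | 0.21 M | 0.10 M | 0.16 M | 0.21 M | 0.210 M | 0.210 M | 0.210 M | 0.210 M |
| second nucleophile | 0.33 M | 0.33 M | 0.33 M | 0.49 M | 0.330 M | 0.330 M (fed, over 20 h) | 0.330 M | 0.330 M |
| temperature | 35 °C | 46 °C | 35 °C | 46 °C |  | 40 °C | 40 °C | 40 °C |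
| remark | run made earlier | run made earlier | run made earlier | run made earlier | the addition at 20 °C, then warmed to 40 °C; the feed brings no volume worth counting | all else is in the flask from the start; the feed brings no volume worth counting | everything together at the start | all else is in the flask from the start; the feed brings no volume worth counting |
| time |  |  |  |  | 30 h | 30 h | 30 h | 30 h |

| run | time / h | target / % |
|---|---|---|
| south-east | 1.00 | 1.9 |
| south-east | 3.00 | 9.3 |
| south-east | 5.00 | 11.9 |
| south-east | 8.00 | 12.4 |
| south-east | 10.0 | 12.3 |
| south-east | 15.0 | 10.1 |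
| south-east | 20.0 | 5.6 |
| east | 1.33 | 7.1 |
| east | 2.00 | 6.5 |
| east | 3.00 | 8.1 |
| east | 5.00 | 5.8 |
| east | 8.00 | 4.3 |
| east | 12.0 | 3.1 |
| east | 20.0 | 0 |
| north-west | 1.33 | 3.0 |
| north-west | 2.00 | 5.4 |
| north-west | 3.00 | 7.6 |
| north-west | 5.00 | 7.9 |
| north-west | 8.00 | 8.3 |
| north-west | 12.0 | 7.7 |
| north-west | 20.0 | 4.2 |
| south-west | 1.50 | 10.0 |
| south-west | 5.00 | 5.9 |
| south-west | 8.00 | 1.2 |
| south-west | 12.0 | 0.1 |
| south-west | 20.0 | 0 |

(readings scatter by 1 percentage point)

* the best flask by amount of target, in percent of the substrate charged; "all alike" if 1.5 percentage points covers them all (Friday's / Sunday's / Thursday's / Saturday's / all alike)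
* amount of target at the end, in percent of the substrate charged, Friday's
* amount of target at the end, in percent of the substrate charged, Sunday's
* amount of target at the end, in percent of the substrate charged, Thursday's
* amount of target at the end, in percent of the substrate charged, Saturday's



Target is made and then lost, and the south-east run has Thursday's charges at 35 °C instead of 40 °C. For Thursday's, the crude bound from above is that peak reading of 12.4 %, and the crude bound from below is zero.

To tighten them I read a halving time, the hours in which target drops by a factor of 2. From 15.0 h to 20.0 h the south-east run goes from 10.1 % to 5.6 %, which reads 5.88 h, my halving time of target. The earlier stretch from 10.0 h reads a gentler 17.6 h. Both carry the scatter of 1 percentage point, and I assume they hold unchanged at 40 °C.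

Starting from the peak reading at 8.00 h, the gentle time gives 5.21 % for Thursday's as the upper end of my bracket, and the steep one gives 0.926 % as its lower end; both ends are estimates, not strict bounds. A feed ending at 20 h at 40 °C, as in Saturday's and Sunday's, leaves 1.70 halvings, fewer than the 3.74 from the peak, so I put Thursday's last; Friday's, held at 20 °C until 20 h, I put first.

The forecast, holding that target “is destroyed once the earlier material is used up”, names Friday's as best, with 7 % for Friday's, 3 % for Sunday's, 1.5 % for Saturday's and 0.5 % for Thursday's, which stands below my bracket, though its range reaches 2 %.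

The flasks give 8.64 % for Friday's, 3.71 % for Sunday's, 5.11 % for Saturday's and 1.43 % for Thursday's, which lies inside my bracket.

    substrate → intermediate (k = 9.10 × 10⁻⁵ s⁻¹, Ea = 88.0 kJ mol⁻¹)
    first nucleophile + intermediate ⇌ target (K = 120 L mol⁻¹, k = 0.0130 L mol⁻¹ s⁻¹, Ea = 50.0 kJ mol⁻¹, ΔH = 5.00 kJ mol⁻¹)
    second nucleophile + intermediate → other capture product (k = 0.0240 L mol⁻¹ s⁻¹, Ea = 50.0 kJ mol⁻¹)
    (constants at 40 °C)

At 30.0 h the slowest mode of Thursday's has a half-life of 6.91 h, far longer than the 0.23 h of the intermediate by capture with second nucleophile. The intermediate of Thursday's stands at 0.0448 %, in a steady state, made at 0.970 of the rate at which it is used up, each step taken net. Carried from the 5.93 % of Thursday's at 15.0 h, my 5.88 h gives 1.01 % at 30.0 h, where the flask holds 1.43 %. Carried from the 13.4 % of Sunday's at 20.0 h, it gives 4.12 % at 30.0 h, where that flask holds 3.71 %.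

(The readings were generated by integration with constants of no real substance.)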